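The route rests on disconnecting the C9–C10 bond of ring B (drimane numbering). Once ring B is viewed at the oxidation level of a C7 enolate, C9–C10 is the bond forged in an oxy-Cope rearrangement, the second alkene of the 1,5-diene being C1–C2 next to the C3 carbonyl. One anionic [3,3] shift of a bicyclo[2.2.2]octenol alkoxide therefore cleaves C2–C7, closes ring B cis-fused to ring A, sets the quaternary C10 and C9, and leaves a C7 enolate that is trapped as the triflate marking the C7–C8 alkene. The precursor is a ketal-protected 2-alkenylbicyclo[2.2.2]oct-5-en-2-ol whose (E)-4-silyloxybut-2-en-2-yl group lies syn to the methylated alkene bridge.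

Key step: step 9

Assumption: the (R)-configured oxazaborolidinium catalyst is taken to expose the same acrylate face toward dienone 6 as toward simple 1,3-dienes, which corresponds to adduct 8 as drawn; should the sense prove opposite, the (S)-catalyst is used and nothing else changes.

Numbering: decalins carry drimane locants (C1–C11). Bicyclic intermediates are named as bicyclo[2.2.2]octenes, whose C1, C2, C3, C4, C5, C6, C7, C8 are drimane C2, C7, C6, C5, C10, C1, C3, C4.

Step 1
Reactants: 1 but-2-yn-1-ol
Product: 2 tert-butyl(but-2-yn-1-yloxy)dimethylsilane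
Conditions: TBSCl, imidazole, CH2Cl2, 0 °C → rt
Reagents that add atoms: tert-butyldimethylsilyl chloride, CC(C)(C)[Si](C)(C)Cl
Why: Routine silylation of a primary alcohol gives an ether that should survive organolithium, hydride and KH conditions and is removed together with the ketal at the end.

Step 2
Reactants: 2 tert-butyl(but-2-yn-1-yloxy)dimethylsilane
Product: 4 (E)-tert-butyl[(3-iodobut-2-en-1-yl)oxy]dimethylsilane, via alkenylzirconocene chloride 3 (not isolated)
Conditions: Cp2Zr(H)Cl (2 equiv), THF, 50 °C; then I2, 0 °C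
Reagents that add atoms: iodine, [I][I]
Why: Hydrozirconation–iodination, in which syn addition of Zr–H (equilibrated by excess Cp2Zr(H)Cl so that zirconium rests on the less hindered, methyl-bearing carbon) and iodinolysis with retention should place iodine trans to the CH2OSi group, the E geometry that anti-hydroalumination of the propargylic alcohol cannot deliver.

Step 3
Reactants: 5 2,4-dimethylphenol
Product: 6 4,6,6-trimethylcyclohexa-2,4-dien-1-one
Conditions: n-BuLi (1.0 equiv), toluene, 0 °C; MeI (0.7 equiv), 110 °C, sealed tube; Claisen alkali wash; chromatography; used at once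
Reagents that add atoms: iodomethane, CI
Why: Alkylative dearomatisation, in which the aggregated lithium phenoxide in a non-polar solvent is C-methylated at its ortho carbons and attack at the methyl-bearing one gives the blocked dienone 6, whereas attack at the free ortho carbon only returns a phenol that is extracted with base and the anisole from O-methylation is removed by chromatography.

Step 4
Reactants: 6 4,6,6-trimethylcyclohexa-2,4-dien-1-one; 7 2,2,2-trifluoroethyl acrylate
Product: 8 2,2,2-trifluoroethyl (1S,2S,4S)-5,8,8-trimethyl-7-oxobicyclo[2.2.2]oct-5-ene-2-carboxylate (endo: ester syn to the C5=C6 bridge)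
Conditions: (R)-3,3-diphenyl-1-(2-methylphenyl)tetrahydro-1H,3H-pyrrolo[1,2-c][1,3,2]oxazaborole (20 mol%), (CF3SO2)2NH (18 mol%), 7 (3 equiv), CH2Cl2, −40 → 0 °C
Reagents that add atoms: none
Why: Catalytic enantioselective Diels–Alder reaction, in which the cationic oxazaborolidine binds the acrylate and leaves the Re face of its α-carbon open (setting C2), the larger diene coefficient at C5 of 6 reinforced by the C4 methyl sends the acrylate CH2 to C5 and the ester-bearing carbon to C2 of the dienone, and endo approach ties both bridgeheads (C1 and C4) to that face, the minor exo adduct being removed by chromatography because it would lead to the antipodal ketone.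

Step 5
Reactants: 8 2,2,2-trifluoroethyl (1S,2S,4S)-5,8,8-trimethyl-7-oxobicyclo[2.2.2]oct-5-ene-2-carboxylate
Product: 9 2,2,2-trifluoroethyl (1S,2S,4S)-7,7-(ethylenedioxy)-5,8,8-trimethylbicyclo[2.2.2]oct-5-ene-2-carboxylate
Conditions: Me3SiOCH2CH2OSiMe3 (3 equiv), Me3SiOTf (10 mol%), CH2Cl2, −78 → 0 °C; pyridine quench
Reagents that add atoms: 1,2-bis(trimethylsilyloxy)ethane, C[Si](C)(C)OCCO[Si](C)(C)C
Why: Noyori ketalisation under aprotic conditions is chosen because the ketone between the gem-dimethyl carbon and the bridgehead is hindered and because no free glycol is present that could transesterify the activated ester, and no stereocentre is touched.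

Step 6
Reactants: 9 2,2,2-trifluoroethyl (1S,2S,4S)-7,7-(ethylenedioxy)-5,8,8-trimethylbicyclo[2.2.2]oct-5-ene-2-carboxylate
Product: 11 2,2,2-trifluoroethyl (1S,2S,4S)-7,7-(ethylenedioxy)-2-hydroxy-5,8,8-trimethylbicyclo[2.2.2]oct-5-ene-2-carboxylate, via potassium ester enolate 10 (not isolated)
Conditions: KN(SiMe3)2, THF, −78 °C; then 2-(phenylsulfonyl)-3-phenyloxaziridine, −78 °C; aq. NH4Cl
Reagents that add atoms: 2-(phenylsulfonyl)-3-phenyloxaziridine, O=S(=O)(c1ccccc1)N1OC1c1ccccc1
Why: Enolate hydroxylation with an N-sulfonyloxaziridine works here because the ester α-hydrogen is the only acidic one, the enolate is kept at −78 °C to avoid loss of trifluoroethoxide, and oxygen should enter from the alkene-bridge face, although the configuration at this carbon is immaterial since it becomes a carbonyl carbon in step 7.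

Step 7
Reactants: 11 2,2,2-trifluoroethyl (1S,2S,4S)-7,7-(ethylenedioxy)-2-hydroxy-5,8,8-trimethylbicyclo[2.2.2]oct-5-ene-2-carboxylate
Product: 13 (1S,4S)-7,7-(ethylenedioxy)-5,8,8-trimethylbicyclo[2.2.2]oct-5-en-2-one, via diol 12 (not isolated)
Conditions: LiBH4, THF, 0 °C → rt; aq. NH4Cl; then NaIO4, THF/pH 7 phosphate buffer, 0 °C → rt
Reagents that add atoms: none
Why: Reduction of the activated α-hydroxy ester to the 1,2-diol followed by periodate glycol cleavage excises the former ester carbon as formaldehyde and leaves the C2 ketone (drimane C7), the ketal, the alkene and both bridgehead stereocentres being inert under these near-neutral conditions.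

Step 8
Reactants: 13 (1S,4S)-7,7-(ethylenedioxy)-5,8,8-trimethylbicyclo[2.2.2]oct-5-en-2-one; 4 (E)-tert-butyl[(3-iodobut-2-en-1-yl)oxy]dimethylsilane
Product: 16 (1S,2R,4S)-2-[(E)-4-(tert-butyldimethylsilyloxy)but-2-en-2-yl]-7,7-(ethylenedioxy)-5,8,8-trimethylbicyclo[2.2.2]oct-5-en-2-ol, via alkenyllithium 14 (not isolated), via alkenylcerium dichloride 15 (not isolated)
Conditions: 4, t-BuLi (2.05 equiv), Et2O, −78 °C; anhydrous CeCl3, THF, −78 °C; then 13, −78 → −40 °C; aq. NH4Cl
Reagents that add atoms: none
Why: Iodine–lithium exchange with retention of alkene geometry, transmetalation to the weakly basic organocerium and 1,2-addition to the enolisable ketone should occur from the face of the alkene bridge, because the opposite face is screened by the ketal and the gem-dimethyl group of the saturated bridge, so that the alkenyl group ends syn to the C5=C6 alkene (2R carbinol) as the rearrangement requires.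

Step 9
Reactants: 16 (1S,2R,4S)-2-[(E)-4-(tert-butyldimethylsilyloxy)but-2-en-2-yl]-7,7-(ethylenedioxy)-5,8,8-trimethylbicyclo[2.2.2]oct-5-en-2-ol
Product: 19 (4aS,5S,8aS)-5-{[(tert-butyldimethylsilyl)oxy]methyl}-2,2-(ethylenedioxy)-1,1,4a,6-tetramethyl-1,2,4a,5,8,8a-hexahydronaphthalen-7-yl trifluoromethanesulfonate, via potassium alkoxide 17 (not isolated), via potassium enolate 18 (not isolated)
Conditions: KH, 18-crown-6, THF, 0 °C → rt; then PhN(SO2CF3)2, −78 → 0 °C; aq. NH4Cl
Reagents that add atoms: N-phenylbis(trifluoromethanesulfonimide), O=S(=O)(N(c1ccccc1)S(=O)(=O)C(F)(F)F)C(F)(F)F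
Why: Deprotonation gives a crown-separated potassium alkoxide whose charge weakens the C2–C7 bond (drimane numbering), and a concerted suprafacial [3,3] shift through the array C9=C8–C7···C2–C1=C10 forms C9–C10 as that bond breaks, the resulting C7 enolate being O-sulfonylated by PhN(SO2CF3)2 before it can equilibrate. The closest known reaction type is the anionic oxy-Cope rearrangement of 2-alkenylbicyclo[2.2.2]oct-5-en-2-ols to cis-fused octalone enolates with in situ triflation, and forming a quaternary carbon next to a substituted alkene terminus is an extension within that class. Ring B (C5–C10) closes in a sigmatropic mode through a six-centre boat transition state, the only one the bicyclic tether allows, so no exo or endo alternative exists. C10 is set by the bicycle, since C9 can reach only the face of the C1=C10 alkene that lies under the alkenyl group, which makes the C10 methyl cis to H5; C9 is set by the E geometry, which in the boat turns the CH2OSi group outward and the C9 hydrogen inward toward C5 and C6 and so places C11 trans to the C10 methyl. The step needs the concerted path to beat stepwise cleavage and needs a regiodefined enolate: the C3 ketal removes the carbonyl that would open a retro-aldol and Michael route, the trans relation of alkoxide and silyl ether across the E alkene prevents silyl transfer, and aprotic crown-ether conditions keep the tetrasubstituted enolate from isomerising before triflation.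

Step 10
Reactants: 19 (4aS,5S,8aS)-5-{[(tert-butyldimethylsilyl)oxy]methyl}-2,2-(ethylenedioxy)-1,1,4a,6-tetramethyl-1,2,4a,5,8,8a-hexahydronaphthalen-7-yl trifluoromethanesulfonate
Product: 20 (4aS,5S,8aS)-5-{[(tert-butyldimethylsilyl)oxy]methyl}-2,2-(ethylenedioxy)-1,1,4a,6-tetramethyl-1,2,3,4,4a,5,8,8a-octahydronaphthalen-7-yl trifluoromethanesulfonate
Conditions: 2-nitrobenzenesulfonylhydrazide (excess, in portions), Et3N, CH2Cl2, rt
Reagents that add atoms: none
Why: Diimide reduction by concerted syn transfer of H2 is confined to the cis-disubstituted C1–C2 alkene because the only other C=C bond is a tetrasubstituted, electron-poor enol triflate, so excess reagent can be used against the hindered alkene and no stereocentre is created or disturbed.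

Step 11
Reactants: 20 (4aS,5S,8aS)-5-{[(tert-butyldimethylsilyl)oxy]methyl}-2,2-(ethylenedioxy)-1,1,4a,6-tetramethyl-1,2,3,4,4a,5,8,8a-octahydronaphthalen-7-yl trifluoromethanesulfonate
Product: 21 tert-butyl{[(1R,4aS,8aS)-6,6-(ethylenedioxy)-2,5,5,8a-tetramethyl-1,4,4a,5,6,7,8,8a-octahydronaphthalen-1-yl]methoxy}dimethylsilane
Conditions: Pd(OAc)2 (5 mol%), PPh3 (10 mol%), Bu3N, HCO2H, DMF, 60 °C
Reagents that add atoms: none
Why: Palladium-catalysed formate reduction of an enol triflate (oxidative addition to zerovalent palladium, formate exchange, decarboxylation and C–H reductive elimination) replaces the sulfonate by hydrogen without moving the double bond, which leaves the C7–C8 alkene of the target.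

Step 12
Reactants: 21 tert-butyl{[(1R,4aS,8aS)-6,6-(ethylenedioxy)-2,5,5,8a-tetramethyl-1,4,4a,5,6,7,8,8a-octahydronaphthalen-1-yl]methoxy}dimethylsilane
Product: 22 (4aS,5R,8aS)-5-(hydroxymethyl)-1,1,4a,6-tetramethyl-3,4,4a,5,8,8a-hexahydronaphthalen-2(1H)-one
Conditions: 1 M aq. HCl, THF, rt
Reagents that add atoms: water, O
Why: Acid hydrolysis removes the dioxolane and the primary silyl ether in one operation, none of C5, C9 and C10 is α to the liberated C3 ketone (C4 is quaternary) so no epimerisation is possible, and dilute acid at rt should not shift the trisubstituted alkene.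

Step 13
Reactants: 22 (4aS,5R,8aS)-5-(hydroxymethyl)-1,1,4a,6-tetramethyl-3,4,4a,5,8,8a-hexahydronaphthalen-2(1H)-one; 23 umbelliferone (7-hydroxy-2H-chromen-2-one)
Product: 24 7-{[(1R,4aS,8aS)-2,5,5,8a-tetramethyl-6-oxo-1,4,4a,5,6,7,8,8a-octahydronaphthalen-1-yl]methoxy}-2H-chromen-2-one
Conditions: PPh3, DIAD, THF, 0 °C → rt
Reagents that add atoms: none
Why: Mitsunobu etherification of the primary C11 alcohol with the acidic 7-hydroxyl of the coumarin forms the aryl ether at a non-stereogenic carbon, tolerates the ketone and the alkene, and keeps the base-sensitive lactone out of every earlier step.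

Compound list
1 | but-2-yn-1-ol | CC#CCO | starting material
2 | tert-butyl(but-2-yn-1-yloxy)dimethylsilane | CC#CCO[Si](C)(C)C(C)(C)C | intermediate
3 | chlorobis(cyclopentadienyl)[(E)-4-(tert-butyldimethylsilyloxy)but-2-en-2-yl]zirconium | C/C(=C\CO[Si](C)(C)C(C)(C)C)[Zr](Cl)(C1C=CC=C1)C1C=CC=C1 | intermediate (not isolated)
4 | (E)-tert-butyl[(3-iodobut-2-en-1-yl)oxy]dimethylsilane | C/C(I)=C\CO[Si](C)(C)C(C)(C)C | intermediate
5 | 2,4-dimethylphenol | Cc1ccc(O)c(C)c1 | starting material
6 | 4,6,6-trimethylcyclohexa-2,4-dien-1-one | CC1=CC(C)(C)C(=O)C=C1 | intermediate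
7 | 2,2,2-trifluoroethyl acrylate | C=CC(=O)OCC(F)(F)F | starting material
8 | 2,2,2-trifluoroethyl (1S,2S,4S)-5,8,8-trimethyl-7-oxobicyclo[2.2.2]oct-5-ene-2-carboxylate (endo) | O=C(OCC(F)(F)F)[C@H]1C[C@H]2C(C)=C[C@@H]1C(=O)C2(C)C | intermediate
9 | 2,2,2-trifluoroethyl (1S,2S,4S)-7,7-(ethylenedioxy)-5,8,8-trimethylbicyclo[2.2.2]oct-5-ene-2-carboxylate | O=C(OCC(F)(F)F)[C@H]1C[C@H]2C(C)=C[C@@H]1C3(OCCO3)C2(C)C | intermediate
10 | potassium enolate of ester 9 | [K+].[O-]C(OCC(F)(F)F)=C1C[C@H]2C(C)=C[C@@H]1C3(OCCO3)C2(C)C | intermediate (not isolated)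
11 | 2,2,2-trifluoroethyl (1S,2S,4S)-7,7-(ethylenedioxy)-2-hydroxy-5,8,8-trimethylbicyclo[2.2.2]oct-5-ene-2-carboxylate (OH syn to the alkene bridge) | O=C(OCC(F)(F)F)[C@]1(O)C[C@H]2C(C)=C[C@@H]1C3(OCCO3)C2(C)C | intermediate
12 | (1S,2S,4S)-7,7-(ethylenedioxy)-2-(hydroxymethyl)-5,8,8-trimethylbicyclo[2.2.2]oct-5-en-2-ol | OC[C@]1(O)C[C@H]2C(C)=C[C@@H]1C3(OCCO3)C2(C)C | intermediate (not isolated)
13 | (1S,4S)-7,7-(ethylenedioxy)-5,8,8-trimethylbicyclo[2.2.2]oct-5-en-2-one | O=C1C[C@H]2C(C)=C[C@@H]1C3(OCCO3)C2(C)C | intermediate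
14 | [(Z)-4-(tert-butyldimethylsilyloxy)but-2-en-2-yl]lithium | [Li]/C(C)=C/CO[Si](C)(C)C(C)(C)C | intermediate (not isolated)
15 | [(E)-4-(tert-butyldimethylsilyloxy)but-2-en-2-yl]cerium dichloride | Cl[Ce](Cl)/C(C)=C/CO[Si](C)(C)C(C)(C)C | intermediate (not isolated)
16 | (1S,2R,4S)-2-[(E)-4-(tert-butyldimethylsilyloxy)but-2-en-2-yl]-7,7-(ethylenedioxy)-5,8,8-trimethylbicyclo[2.2.2]oct-5-en-2-ol (alkenyl syn to the alkene bridge) | C/C(=C\CO[Si](C)(C)C(C)(C)C)[C@@]1(O)C[C@H]2C(C)=C[C@@H]1C3(OCCO3)C2(C)C | intermediate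
17 | potassium alkoxide of 16 | [K+].C/C(=C\CO[Si](C)(C)C(C)(C)C)[C@@]1([O-])C[C@H]2C(C)=C[C@@H]1C3(OCCO3)C2(C)C | intermediate (not isolated)
18 | potassium C7 enolate of the cis-fused decalin (drimane C5 S, C9 S, C10 S; C1–C2 alkene, C3 ketal, C11 OTBS) | [K+].CC1=C([O-])C[C@@H]2C(C)(C)C3(OCCO3)C=C[C@]2(C)[C@@H]1CO[Si](C)(C)C(C)(C)C | intermediate (not isolated)
19 | (4aS,5S,8aS)-5-{[(tert-butyldimethylsilyl)oxy]methyl}-2,2-(ethylenedioxy)-1,1,4a,6-tetramethyl-1,2,4a,5,8,8a-hexahydronaphthalen-7-yl trifluoromethanesulfonate (drimane C5 S, C9 S, C10 S; H5 cis to the C10 methyl, C11 trans to it) | CC1=C(OS(=O)(=O)C(F)(F)F)C[C@@H]2C(C)(C)C3(OCCO3)C=C[C@]2(C)[C@@H]1CO[Si](C)(C)C(C)(C)C | intermediate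
20 | (4aS,5S,8aS)-5-{[(tert-butyldimethylsilyl)oxy]methyl}-2,2-(ethylenedioxy)-1,1,4a,6-tetramethyl-1,2,3,4,4a,5,8,8a-octahydronaphthalen-7-yl trifluoromethanesulfonate | CC1=C(OS(=O)(=O)C(F)(F)F)C[C@@H]2C(C)(C)C3(OCCO3)CC[C@]2(C)[C@@H]1CO[Si](C)(C)C(C)(C)C | intermediate
21 | tert-butyl{[(1R,4aS,8aS)-6,6-(ethylenedioxy)-2,5,5,8a-tetramethyl-1,4,4a,5,6,7,8,8a-octahydronaphthalen-1-yl]methoxy}dimethylsilane (drimane C5 S, C9 R, C10 S) | CC1=CC[C@@H]2C(C)(C)C3(OCCO3)CC[C@]2(C)[C@@H]1CO[Si](C)(C)C(C)(C)C | intermediate
22 | (4aS,5R,8aS)-5-(hydroxymethyl)-1,1,4a,6-tetramethyl-3,4,4a,5,8,8a-hexahydronaphthalen-2(1H)-one | CC1=CC[C@@H]2C(C)(C)C(=O)CC[C@]2(C)[C@@H]1CO | intermediate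
23 | umbelliferone (7-hydroxy-2H-chromen-2-one) | O=c1ccc2ccc(O)cc2o1 | starting material
24 | 7-{[(1R,4aS,8aS)-2,5,5,8a-tetramethyl-6-oxo-1,4,4a,5,6,7,8,8a-octahydronaphthalen-1-yl]methoxy}-2H-chromen-2-one (drimane C5 S, C9 R, C10 S) | CC1=CC[C@@H]2C(C)(C)C(=O)CC[C@]2(C)[C@@H]1COc1ccc2ccc(=O)oc2c1 | target

Total step count: 13. Longest linear sequence: 11 steps (5 to 24, steps 3–13); steps 1–2 make the side fragment 4.

Steps most likely to fail

Step 9. The alkoxide may cleave the C2–C7 bond heterolytically, or revert to ketone and alkenyl anion, faster than C9 bonds to the methyl-bearing C10; this would give ring-opened or non-stereospecifically reclosed material. The hindered enolate may also be protonated before it is triflated. The fallback is the neutral, thermal variant, which avoids free anions. It sets out from 16, which is silylated (1-(trimethylsilyl)imidazole, CH2Cl2) to the trimethylsilyl ether of 16 F1. Thermolysis of F1 (decalin, 220–250 °C, sealed base-washed tube) through the same boat array should give the trimethylsilyl enol ether F2. MeLi (THF, 0 °C) cleaves the O–Si bond regiospecifically to the lithium enolate F3, and PhN(SO2CF3)2 converts it into 19, where the route is rejoined.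

Step 4. The Lewis-basic dienone carbonyl may sequester the boron catalyst, so that turnover is slow and acid-induced dienone–phenol rearrangement or dimerisation of 6 takes over. Facial and endo selectivity may also be too low for this electron-poorer diene. The fallback replaces catalysis by resolution. It sets out from 6 and 7, whose uncatalysed cycloaddition (toluene, 90 °C) should give the racemic endo adduct rac-8 F4. Mild saponification (LiOH, THF/H2O, 0 °C) gives the racemic keto acid F5. Crystallisation with 1-phenylethylamine (whichever enantiomer gives the less soluble salt of the wanted acid) provides the salt F6. Acidification liberates the (1S,2S,4S)-acid F7, and esterification (CF3CH2OH, EDC·HCl, DMAP, CH2Cl2) returns 8.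

Step 3. Methylation at the unsubstituted ortho carbon and at oxygen competes with attack at the methyl-bearing carbon. The phenol so formed can be methylated again to a tetramethyl dienone that is hard to remove, and 6 dimerises on standing. The fallback builds the dienone without a regiochemical choice. It sets out from 5, which is O-methylated (MeI, K2CO3, acetone) to 2,4-dimethylanisole F8. Birch reduction (Li, liquid NH3, t-BuOH, THF, −78 °C) gives 1-methoxy-2,4-dimethylcyclohexa-1,4-diene F9. Aqueous HCl hydrolyses and conjugates it to racemic 4,6-dimethylcyclohex-2-en-1-one F10. Kinetic α′-methylation (LiN(i-Pr)2, THF, −78 °C; MeI) gives racemic 4,6,6-trimethylcyclohex-2-en-1-one F11. Dehydrogenation at the γ,δ-position (chloranil, t-BuOH, reflux; the α′-carbon is blocked) returns 6.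

Further compounds
F1 | step 9 | trimethylsilyl ether of carbinol 16 | C/C(=C\CO[Si](C)(C)C(C)(C)C)[C@@]1(O[Si](C)(C)C)C[C@H]2C(C)=C[C@@H]1C3(OCCO3)C2(C)C
F2 | step 9 | C7 trimethylsilyl enol ether of the cis-fused decalin (C1–C2 alkene, C3 ketal, C11 OTBS) | CC1=C(O[Si](C)(C)C)C[C@@H]2C(C)(C)C3(OCCO3)C=C[C@]2(C)[C@@H]1CO[Si](C)(C)C(C)(C)C
F3 | step 9 | lithium C7 enolate of the cis-fused decalin | [Li+].CC1=C([O-])C[C@@H]2C(C)(C)C3(OCCO3)C=C[C@]2(C)[C@@H]1CO[Si](C)(C)C(C)(C)C
F4 | step 4 | rac-8, racemic endo 2,2,2-trifluoroethyl 5,8,8-trimethyl-7-oxobicyclo[2.2.2]oct-5-ene-2-carboxylate (relative configuration shown) | O=C(OCC(F)(F)F)[C@H]1C[C@H]2C(C)=C[C@@H]1C(=O)C2(C)C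
F5 | step 4 | racemic endo 5,8,8-trimethyl-7-oxobicyclo[2.2.2]oct-5-ene-2-carboxylic acid (relative configuration shown) | O=C(O)[C@H]1C[C@H]2C(C)=C[C@@H]1C(=O)C2(C)C
F6 | step 4 | 1-phenylethylammonium (1S,2S,4S)-5,8,8-trimethyl-7-oxobicyclo[2.2.2]oct-5-ene-2-carboxylate (amine stereochemistry not shown) | CC([NH3+])c1ccccc1.[O-]C(=O)[C@H]1C[C@H]2C(C)=C[C@@H]1C(=O)C2(C)C
F7 | step 4 | (1S,2S,4S)-5,8,8-trimethyl-7-oxobicyclo[2.2.2]oct-5-ene-2-carboxylic acid (single enantiomer) | O=C(O)[C@H]1C[C@H]2C(C)=C[C@@H]1C(=O)C2(C)C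
F8 | step 3 | 2,4-dimethylanisole | COc1ccc(C)cc1C
F9 | step 3 | 1-methoxy-2,4-dimethylcyclohexa-1,4-diene | COC1=C(C)CC(C)=CC1
F10 | step 3 | 4,6-dimethylcyclohex-2-en-1-one (racemic mixture of diastereomers) | CC1CC(C)C(=O)C=C1
F11 | step 3 | 4,6,6-trimethylcyclohex-2-en-1-one (racemic) | CC1CC(C)(C)C(=O)C=C1
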